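A direct plan would cut the diaryl ether at the O–aryl bond of ring B. It would couple the di-ortho-substituted phenol A1 (ring A; acid carried as aldehyde, pentyl as pentenyl) with the ortho-bromobenzoate A2 under copper catalysis to give A3, which would then be oxidised and hydrogenated.
Its weakest steps would be:
(i) the Ullmann-type C–O coupling, because the phenol oxygen would be flanked on both sides, and hot base would meet an aldehyde and an enolisable ketone placed to cyclise onto the neighbouring ester;
(ii) the persulfate hydroxylation of salicylaldehyde A4 that would bring in this phenol oxygen, because such oxidations stall at low conversion and the aldehyde would suffer;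
(iii) the deprotonation of dihalide A5 between bromine and iodine for carboxylation, because halogen migration, aryne formation and metalation next to the ether oxygen would compete.
Both rings would also be dressed one substituent at a time, which would add length without complexity.

The route builds ring A (C1 CO2H, C2 pentyl, C3 OAr, C4 OMe, C5 H, C6 OH) around an ether oxygen that is already in place. The O–C3 bond is made by SN2 while C3 is still an sp3 allylic carbon. The meta-dioxygenation C4/C6 beside the C1 carboxyl is the signature of a vinylketene acetal–alkynoate Diels–Alder reaction: one cycloaddition–aromatisation forms C2–C3 and C1–C6, closes ring A and places all five substituents. No hindered aryl C–O coupling, no arene hydroxylation and no metalation between halogens remains. Ring B comes from a symmetric phloroglucinol ester by desymmetrisation, its side chain by a late Heck reaction.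

Key step: step 6

Assumption: the target SMILES holds no stereocentre and no stereogenic double bond, so the compound is achiral and no enantiocontrol is needed. Ring A is numbered as in the benzoic acid name (C1 = carbon that bears the carboxyl group).

Step 1
Reactants: 1 methyl 2,4,6-trihydroxybenzoate
Product: 2 methyl 4-(benzyloxy)-2,6-dihydroxybenzoate
Conditions: BnBr (1.0 eq), K2CO3 (1.0 eq), acetone, rt
Reagents that add atoms: benzyl bromide, BrCc1ccccc1
Why: Williamson etherification is selective for the 4-OH, the only hydroxyl that is not hydrogen-bonded to the ester and the most acidic one, and it keeps the two remaining phenols equivalent.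

Step 2
Reactants: 2 methyl 4-(benzyloxy)-2,6-dihydroxybenzoate
Product: 3 methyl 4-(benzyloxy)-2-hydroxy-6-[(trifluoromethanesulfonyl)oxy]benzoate
Conditions: Tf2O (1.0 eq), pyridine, CH2Cl2, −20 → 0 °C
Reagents that add atoms: trifluoromethanesulfonic anhydride, O=S(=O)(OS(=O)(=O)C(F)(F)F)C(F)(F)F
Why: O-Sulfonylation of one of two equivalent phenols (desymmetrisation) should stop after the first triflation, because the electron-poorer ring and the strong hydrogen bond of the last OH to the ester carbonyl slow the second one.

Step 3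
Reactants: 3 methyl 4-(benzyloxy)-2-hydroxy-6-[(trifluoromethanesulfonyl)oxy]benzoate; 4 methyl (E)-4-chloro-3-methoxybut-2-enoate
Product: 5 methyl 4-(benzyloxy)-2-{[(2E)-2,4-dimethoxy-4-oxobut-2-en-1-yl]oxy}-6-[(trifluoromethanesulfonyl)oxy]benzoate
Conditions: K2CO3 (1.5 eq), DMF, 45 °C
Reagents that add atoms: none
Why: Williamson SN2 displacement at a primary allylic chloride forms the future hindered O–C3 bond of the diaryl ether while C3 is an unhindered sp3 carbon, leaves the alkene geometry untouched and is mild enough for the aryl triflate.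

Step 4
Reactants: 5 methyl 4-(benzyloxy)-2-{[(2E)-2,4-dimethoxy-4-oxobut-2-en-1-yl]oxy}-6-[(trifluoromethanesulfonyl)oxy]benzoate
Product: 6 methyl 4-(benzyloxy)-2-{[(1Z)-2,4-dimethoxy-4-(trimethylsilyloxy)buta-1,3-dien-1-yl]oxy}-6-[(trifluoromethanesulfonyl)oxy]benzoate (ketene acetal geometry undefined and without consequence)
Conditions: TMSOTf (1.5 eq), Et3N (2.5 eq), Et2O, 0 °C → rt; pentane, filtration under Ar, concentration; used crude
Reagents that add atoms: trimethylsilyl trifluoromethanesulfonate, C[Si](C)(C)OS(=O)(=O)C(F)(F)F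
Why: Soft enolisation with a silyl triflate and a tertiary amine, known for β-oxygenated enoates such as dioxinones, tetronates and silylated acetoacetates, O-silylates the ester carbonyl and removes a γ-proton without forming a carbanion that could attack the ortho ester or the triflate, and allylic 1,3-strain against the cis ester carbon should place the aryloxy group beside the methoxy group (1Z, the outward position that the s-cis diene needs).

Step 5
Reactants: 7 oct-2-ynoic acid
Product: 8 benzyl oct-2-ynoate
Conditions: BnBr (1.05 eq), K2CO3 (1.1 eq), DMF, rt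
Reagents that add atoms: benzyl bromide, BrCc1ccccc1
Why: Carboxylate O-alkylation (SN2) gives the benzyl ester, which distinguishes the ring A carboxyl from the methyl ester of ring B and falls in the last step.

Step 6
Reactants: 6 methyl 4-(benzyloxy)-2-{[(1Z)-2,4-dimethoxy-4-(trimethylsilyloxy)buta-1,3-dien-1-yl]oxy}-6-[(trifluoromethanesulfonyl)oxy]benzoate; 8 benzyl oct-2-ynoate
Product: 11 benzyl 3-{5-(benzyloxy)-2-(methoxycarbonyl)-3-[(trifluoromethanesulfonyl)oxy]phenoxy}-6-hydroxy-4-methoxy-2-pentylbenzoate, via cyclohexa-1,4-diene cycloadduct 9 (not isolated), via aryl silyl ether 10 (not isolated)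
Conditions: 8 (3 eq), N,O-bis(trimethylsilyl)acetamide (BSA, 1.2 eq), toluene, sealed tube, 140 °C, Ar; then 1 M HCl, THF, rt
Reagents that add atoms: none
Why: This is a normal-electron-demand Diels–Alder reaction followed by aromatisation, the benzannulation known for Brassard- and Chan-type vinylketene acetals with alk-2-ynoates as a route to resorcylates, run here on a diene whose terminus already carries the aryloxy group. The concerted but asynchronous [4π+2π] closure forms C2–C3 in advance (diene terminus to the β-carbon of 8) and C1–C6 behind it (ketene acetal carbon to the α-carbon), and so closes the six-membered ring A in one intermolecular cycloaddition. The regiochemistry needed is secured by the three oxygen donors on C6, C6 and C4 of the diene, which put the largest HOMO coefficient on the carbon that bears the only weakly donating, ester- and triflate-substituted aryloxy group, matched with the largest LUMO coefficient at the β-carbon of the ynoate. In 9 the carbon C6 carries two oxygen leaving groups and no hydrogen, whereas C3 carries the only sp3 ring hydrogen, so aromatisation can proceed only by 1,4-loss of methanol and the aryloxy group cannot be expelled productively. The two stereocentres of 9 (C3 and C6, formed without control) are both erased, BSA traps the methanol before it can protonate unreacted 6, and dilute acid cleaves the aryl silyl ether 10. Triflate, benzyl ether and both esters are inert to heat in the absence of metal, strong acid or base.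

Step 7
Reactants: 11 benzyl 3-{5-(benzyloxy)-2-(methoxycarbonyl)-3-[(trifluoromethanesulfonyl)oxy]phenoxy}-6-hydroxy-4-methoxy-2-pentylbenzoate; 12 pent-1-en-3-one (ethyl vinyl ketone)
Product: 13 benzyl 3-{5-(benzyloxy)-2-(methoxycarbonyl)-3-[(1E)-3-oxopent-1-en-1-yl]phenoxy}-6-hydroxy-4-methoxy-2-pentylbenzoate
Conditions: Pd(OAc)2 (5 mol%), dppp (6 mol%), Et3N (2 eq), 12 (2 eq), BHT (trace), DMF, 80 °C
Reagents that add atoms: none
Why: The Mizoroki–Heck reaction of an aryl triflate activated by its ortho ester with an electron-poor vinyl ketone gives terminal arylation whichever pathway (neutral or cationic) operates, and any reductive-Heck product would converge on the target in the last step.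

Step 8
Reactants: 13 benzyl 3-{5-(benzyloxy)-2-(methoxycarbonyl)-3-[(1E)-3-oxopent-1-en-1-yl]phenoxy}-6-hydroxy-4-methoxy-2-pentylbenzoate
Product: 14 epiphorellic acid 2, 6-hydroxy-3-[5-hydroxy-2-(methoxycarbonyl)-3-(3-oxopentyl)phenoxy]-4-methoxy-2-pentylbenzoic acid
Conditions: H2 (1 atm), 10% Pd/C, EtOAc, rt
Reagents that add atoms: none
Why: Catalytic hydrogenation saturates the enone C=C bond and hydrogenolyses the benzyl ether and the benzyl ester in one operation, while the dialkyl ketone, methyl ester, aryl methyl ether and diaryl ether are inert.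

Compound list
1 | methyl 2,4,6-trihydroxybenzoate | COC(=O)c1c(O)cc(O)cc1O | starting material
2 | methyl 4-(benzyloxy)-2,6-dihydroxybenzoate | COC(=O)c1c(O)cc(OCc2ccccc2)cc1O | intermediate
3 | methyl 4-(benzyloxy)-2-hydroxy-6-[(trifluoromethanesulfonyl)oxy]benzoate | COC(=O)c1c(O)cc(OCc2ccccc2)cc1OS(=O)(=O)C(F)(F)F | intermediate
4 | methyl (E)-4-chloro-3-methoxybut-2-enoate | COC(=O)/C=C(/OC)CCl | starting material
5 | methyl 4-(benzyloxy)-2-{[(2E)-2,4-dimethoxy-4-oxobut-2-en-1-yl]oxy}-6-[(trifluoromethanesulfonyl)oxy]benzoate | COC(=O)/C=C(/OC)COc1cc(OCc2ccccc2)cc(OS(=O)(=O)C(F)(F)F)c1C(=O)OC | intermediate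
6 | methyl 4-(benzyloxy)-2-{[(1Z)-2,4-dimethoxy-4-(trimethylsilyloxy)buta-1,3-dien-1-yl]oxy}-6-[(trifluoromethanesulfonyl)oxy]benzoate | COC(=O)c1c(O/C=C(\OC)C=C(OC)O[Si](C)(C)C)cc(OCc2ccccc2)cc1OS(=O)(=O)C(F)(F)F | intermediate
7 | oct-2-ynoic acid | CCCCCC#CC(=O)O | starting material
8 | benzyl oct-2-ynoate | CCCCCC#CC(=O)OCc1ccccc1 | intermediate
9 | benzyl 3-{5-(benzyloxy)-2-(methoxycarbonyl)-3-[(trifluoromethanesulfonyl)oxy]phenoxy}-4,6-dimethoxy-2-pentyl-6-(trimethylsilyloxy)cyclohexa-1,4-diene-1-carboxylate (racemic mixture of diastereomers) | CCCCCC1=C(C(=O)OCc2ccccc2)C(OC)(O[Si](C)(C)C)C=C(OC)C1Oc1cc(OCc2ccccc2)cc(OS(=O)(=O)C(F)(F)F)c1C(=O)OC | intermediate (not isolated)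
10 | benzyl 3-{5-(benzyloxy)-2-(methoxycarbonyl)-3-[(trifluoromethanesulfonyl)oxy]phenoxy}-4-methoxy-2-pentyl-6-(trimethylsilyloxy)benzoate | CCCCCc1c(Oc2cc(OCc3ccccc3)cc(OS(=O)(=O)C(F)(F)F)c2C(=O)OC)c(OC)cc(O[Si](C)(C)C)c1C(=O)OCc1ccccc1 | intermediate (not isolated)
11 | benzyl 3-{5-(benzyloxy)-2-(methoxycarbonyl)-3-[(trifluoromethanesulfonyl)oxy]phenoxy}-6-hydroxy-4-methoxy-2-pentylbenzoate | CCCCCc1c(Oc2cc(OCc3ccccc3)cc(OS(=O)(=O)C(F)(F)F)c2C(=O)OC)c(OC)cc(O)c1C(=O)OCc1ccccc1 | intermediate
12 | pent-1-en-3-one | C=CC(=O)CC | starting material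
13 | benzyl 3-{5-(benzyloxy)-2-(methoxycarbonyl)-3-[(1E)-3-oxopent-1-en-1-yl]phenoxy}-6-hydroxy-4-methoxy-2-pentylbenzoate | CCCCCc1c(Oc2cc(OCc3ccccc3)cc(/C=C/C(=O)CC)c2C(=O)OC)c(OC)cc(O)c1C(=O)OCc1ccccc1 | intermediate
14 | epiphorellic acid 2 | CCCCCc1c(Oc2cc(O)cc(CCC(=O)CC)c2C(=O)OC)c(OC)cc(O)c1C(=O)O | target

Total step count: 8. Longest linear sequence: 7 (steps 1–4 and 6–8; step 5 is a one-step branch).

Steps most likely to fail

1. Step 6.
- Risk: The cycloaddition may be too slow. A diene substituted at its reacting terminus must bond to the alkyl-bearing β-carbon of an only moderately activated alkyne, so thermal decay, silyl migration or protonation of the diene may win.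
- Fallback: It sets out from 6 and comes back at 11. The alkyne would be replaced by the allene benzyl octa-2,3-dienoate F1. F1 would be made by Wittig reaction of benzyl (triphenylphosphoranylidene)acetate with butylketene, generated from hexanoyl chloride and Et3N (CH2Cl2, 0 °C → rt). Its activated 2,3-double bond offers an sp-hybridised, sterically open β-carbon. It should add 6 at 80–100 °C in toluene with the same orientation to give the 2-pentylidene cycloadduct F2. Dilute HCl in THF followed by catalytic DBU would collapse the silyl methyl ketal and move the exocyclic double bond into the ring (prototropic aromatisation) to give 11.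

2. Step 4.
- Risk: γ-Deprotonation of the silylated vinylogous carbonate may be incomplete, or C-silylation may compete. The aryloxy group may also end up in the inward position, which blocks the s-cis conformation.
- Fallback: It sets out from 5 and comes back at 11. The enol ether would be hydrolysed (1 M HCl, THF, rt) to the β-keto ester methyl 4-(benzyloxy)-2-(4-methoxy-2,4-dioxobutoxy)-6-[(trifluoromethanesulfonyl)oxy]benzoate F3. This is the substrate class for which double silylation with TMSOTf/Et3N is established, and it would give the Chan-type 1,3-bis(silyloxy)diene F4. Cycloaddition with 8 under the conditions of step 6 would pass through the cycloadduct F5. Acid work-up would then give the 4,6-dihydroxybenzoate F6. MeI (1.05 eq) and K2CO3 in acetone would methylate the only non-chelated phenol (C4–OH) to give 11.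

3. Step 7.
- Risk: Insertion at the triflate next to the twisted ester may be slow. Hydrolysis of the triflate, polymerisation of the vinyl ketone or oxa-Michael addition of the free phenol may then take over.
- Fallback: It sets out from 11 and comes back at 14, and it replaces the alkene insertion by a homoenolate cross-coupling. 1-Ethylcyclopropan-1-ol F7 would be made by Kulinkovich reaction of methyl propanoate with EtMgBr and catalytic Ti(OiPr)4. It would be coupled with 11 using Pd(OAc)2, XPhos and Cs2CO3 in toluene at 80 °C. β-Carbon elimination of the palladium cyclopropoxide and reductive elimination would give the saturated ketone benzyl 3-[5-(benzyloxy)-2-(methoxycarbonyl)-3-(3-oxopentyl)phenoxy]-6-hydroxy-4-methoxy-2-pentylbenzoate F8. Hydrogenolysis under the conditions of step 8 would convert F8 into 14.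

Further compounds
F1 | step 6 | benzyl octa-2,3-dienoate (racemic) | CCCCC=C=CC(=O)OCc1ccccc1
F2 | step 6 | benzyl 3-{5-(benzyloxy)-2-(methoxycarbonyl)-3-[(trifluoromethanesulfonyl)oxy]phenoxy}-4,6-dimethoxy-2-pentylidene-6-(trimethylsilyloxy)cyclohex-4-ene-1-carboxylate (mixture of stereoisomers) | CCCCC=C1C(Oc2cc(OCc3ccccc3)cc(OS(=O)(=O)C(F)(F)F)c2C(=O)OC)C(OC)=CC(OC)(O[Si](C)(C)C)C1C(=O)OCc1ccccc1
F3 | step 4 | methyl 4-(benzyloxy)-2-(4-methoxy-2,4-dioxobutoxy)-6-[(trifluoromethanesulfonyl)oxy]benzoate | COC(=O)CC(=O)COc1cc(OCc2ccccc2)cc(OS(=O)(=O)C(F)(F)F)c1C(=O)OC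
F4 | step 4 | methyl 4-(benzyloxy)-2-{[(1Z)-4-methoxy-2,4-bis(trimethylsilyloxy)buta-1,3-dien-1-yl]oxy}-6-[(trifluoromethanesulfonyl)oxy]benzoate | COC(=O)c1c(O/C=C(\O[Si](C)(C)C)C=C(OC)O[Si](C)(C)C)cc(OCc2ccccc2)cc1OS(=O)(=O)C(F)(F)F
F5 | step 4 | benzyl 3-{5-(benzyloxy)-2-(methoxycarbonyl)-3-[(trifluoromethanesulfonyl)oxy]phenoxy}-6-methoxy-2-pentyl-4,6-bis(trimethylsilyloxy)cyclohexa-1,4-diene-1-carboxylate (mixture of stereoisomers) | CCCCCC1=C(C(=O)OCc2ccccc2)C(OC)(O[Si](C)(C)C)C=C(O[Si](C)(C)C)C1Oc1cc(OCc2ccccc2)cc(OS(=O)(=O)C(F)(F)F)c1C(=O)OC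
F6 | step 4 | benzyl 3-{5-(benzyloxy)-2-(methoxycarbonyl)-3-[(trifluoromethanesulfonyl)oxy]phenoxy}-4,6-dihydroxy-2-pentylbenzoate | CCCCCc1c(Oc2cc(OCc3ccccc3)cc(OS(=O)(=O)C(F)(F)F)c2C(=O)OC)c(O)cc(O)c1C(=O)OCc1ccccc1
F7 | step 7 | 1-ethylcyclopropan-1-ol | CCC1(O)CC1
F8 | step 7 | benzyl 3-[5-(benzyloxy)-2-(methoxycarbonyl)-3-(3-oxopentyl)phenoxy]-6-hydroxy-4-methoxy-2-pentylbenzoate | CCCCCc1c(Oc2cc(OCc3ccccc3)cc(CCC(=O)CC)c2C(=O)OC)c(OC)cc(O)c1C(=O)OCc1ccccc1
A1 | direct plan | 6-(benzyloxy)-3-hydroxy-4-methoxy-2-[(E)-pent-2-en-1-yl]benzaldehyde | CC/C=C/Cc1c(O)c(OC)cc(OCc2ccccc2)c1C=O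
A2 | direct plan | methyl 4-(benzyloxy)-2-bromo-6-(3-oxopentyl)benzoate | CCC(=O)CCc1cc(OCc2ccccc2)cc(Br)c1C(=O)OC
A3 | direct plan | methyl 4-(benzyloxy)-2-{4-(benzyloxy)-3-formyl-6-methoxy-2-[(E)-pent-2-en-1-yl]phenoxy}-6-(3-oxopentyl)benzoate | CC/C=C/Cc1c(Oc2cc(OCc3ccccc3)cc(CCC(=O)CC)c2C(=O)OC)c(OC)cc(OCc2ccccc2)c1C=O
A4 | direct plan | 2-hydroxy-4-methoxybenzaldehyde | COc1ccc(C=O)c(O)c1
A5 | direct plan | 1-(benzyloxy)-3-bromo-5-iodobenzene | Brc1cc(I)cc(OCc2ccccc2)c1
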